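**Plan**
1. Retrosynthesis: the C5–C1' bond between ring B and the 5-phenylpentyl chain is cut first. Then the C8 O–CH3 and C8–H bonds are cut, back to a C8 ketone masked as a ketal. Ring A is opened at N1–C2/N1–C8a (O-for-N exchange of a 4-pyranone), O1–C2, C2–C3 and C4–C4a.
2. Forward: ring B is bought as cyclohexane-1,2-dione. Ring A is built on it (Claisen acylation, dianion acetylation, pyranone closure, exchange to the N-methoxy-4-pyridone). The C8 ketone is then unmasked, reduced and methylated, and the chain is joined last as 5-phenylpent-1-ene.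
3. Enabling feature: the C4 carbonyl oxygen of ring A lies peri to the C5 methylene of ring B. A metal held on O4 reaches C5–H through a five-membered O4–C4–C4a–C5–metal chelate, and no other C–H bond can form such a chelate with O4.
4. Stereochemistry: C8 (R) comes from catalyst-controlled asymmetric transfer hydrogenation. C5 (S) comes from substrate control in the last step: N1–OMe/C8–OMe peri strain makes the in-plane C5–H the one cis to the C8 methoxy group.

Key step: step 8

Remark: quinolone numbering is used throughout (ring A = N1, C2, C3, C4, C4a, C8a; ring B = C4a, C5 to C8, C8a); 4-pyranones and 4-pyridones are written in aromatic SMILES form, and compounds 1, 3, 5, 8 and 13 are taken as commercial.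

**Step 1**
Reactants: 1 cyclohexane-1,2-dione
Product: 2 1,4-dioxaspiro[4.5]decan-6-one
Conditions: HOCH2CH2OH (1.05 equiv), TsOH·H2O (cat.), benzene, reflux, Dean–Stark
Reagents that add atoms: ethylene glycol, OCCO
Why: Acid-catalysed ketalisation with azeotropic removal of water converts one carbonyl of the 1,2-dione into the dioxolane, and the remaining ketone, now next to a quaternary ketal carbon, is hindered toward a second ketalisation, which masks the future C8 oxygen and leaves the future C4a as the only enolisable position.

**Step 2**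
Reactants: 2 1,4-dioxaspiro[4.5]decan-6-one; 3 methyl 2-methoxyacetate
Product: 4 7-(2-methoxyacetyl)-1,4-dioxaspiro[4.5]decan-6-one
Conditions: NaH (2.2 equiv), THF, 0 °C to reflux; AcOH quench
Reagents that add atoms: none
Why: Crossed Claisen condensation: the sodium enolate of 2 can form only on the CH2 side (the other α-carbon is the ketal carbon), it attacks the activated α-alkoxy ester, and deprotonation of the β-diketone pulls the equilibrium, which places C4 and C3 with its methoxy group on the future C4a.

**Step 3**
Reactants: 4 7-(2-methoxyacetyl)-1,4-dioxaspiro[4.5]decan-6-one; 5 N-methoxy-N-methylacetamide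
Product: 7 3-methoxy-2-methyl-6,7-dihydro-5H-spiro[chromene-8,2'-[1,3]dioxolan]-4-one, via triketone 6 (not isolated)
Conditions: LiN(iPr)2 (2.3 equiv), THF, −78 to 0 °C; 5 (1.2 equiv), −78 °C to rt; AcOH quench; crude 6, TsOH·H2O (cat.), toluene, reflux, Dean–Stark
Reagents that add atoms: none
Why: γ-Acylation of a β-diketone dianion: the second deprotonation can occur only at the methoxy-bearing CH2, this terminal carbanion is acetylated by the N-methoxy-N-methylamide without over-addition, and acid-catalysed cyclodehydration of the 1,3,5-triketone (enol oxygen onto the methyl ketone, then loss of water) closes the 4-pyranone while water removal keeps the ketal.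

**Step 4**
Reactants: 7 3-methoxy-2-methyl-6,7-dihydro-5H-spiro[chromene-8,2'-[1,3]dioxolan]-4-one; 8 O-methylhydroxylamine hydrochloride
Product: 9 1,3-dimethoxy-2-methyl-6,7-dihydro-5H-spiro[quinoline-8,2'-[1,3]dioxolan]-4(1H)-one
Conditions: NaOAc (3 equiv), EtOH, 85 °C, sealed tube
Reagents that add atoms: none
Why: Pyranone-to-pyridone exchange (addition of the amine at C2 or C8a, ring opening, recyclisation through nitrogen and dehydration): the α-effect nucleophile O-methylhydroxylamine replaces the ring oxygen by N–OMe in one operation, and the pyranone template ensures that nitrogen bridges C2 and C8a.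

**Step 5**
Reactants: 9 1,3-dimethoxy-2-methyl-6,7-dihydro-5H-spiro[quinoline-8,2'-[1,3]dioxolan]-4(1H)-one
Product: 10 1,3-dimethoxy-2-methyl-6,7-dihydroquinoline-4,8(1H,5H)-dione
Conditions: 2 M aq. HCl, THF, 50 °C
Reagents that add atoms: water, O
Why: Acid-catalysed ketal hydrolysis unmasks the C8 ketone, while the methyl ethers and the N–OMe group are inert to dilute aqueous acid.

**Step 6**
Reactants: 10 1,3-dimethoxy-2-methyl-6,7-dihydroquinoline-4,8(1H,5H)-dione
Product: 11 (R)-8-hydroxy-1,3-dimethoxy-2-methyl-5,6,7,8-tetrahydroquinolin-4(1H)-one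
Conditions: RuCl[(R,R)-TsDPEN](p-cymene) (2 mol %), HCO2H/Et3N (5:2 azeotrope), CH2Cl2, 30 °C
Reagents that add atoms: none
Why: Noyori-type asymmetric transfer hydrogenation: the ketone is of the aryl alkyl (1-tetralone) type with ring A in the aryl role, so the (R,R)-TsDPEN complex of divalent ruthenium should deliver hydride to the face that gives the (R)-carbinol at C8 (catalyst control), and the vinylogous amide carbonyl at C4 is not reduced.

**Step 7**
Reactants: 11 (R)-8-hydroxy-1,3-dimethoxy-2-methyl-5,6,7,8-tetrahydroquinolin-4(1H)-one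
Product: 12 (R)-1,3,8-trimethoxy-2-methyl-5,6,7,8-tetrahydroquinolin-4(1H)-one
Conditions: NaH (1.2 equiv), MeI (1.5 equiv), THF, 0 °C to rt
Reagents that add atoms: iodomethane, CI
Why: Williamson ether synthesis: the sodium alkoxide is methylated at oxygen and the C8–O bond is not broken, so the (R) configuration is retained.

**Step 8**
Reactants: 12 (R)-1,3,8-trimethoxy-2-methyl-5,6,7,8-tetrahydroquinolin-4(1H)-one; 13 5-phenylpent-1-ene
Product: 14 (5S,8R)-1,3,8-trimethoxy-2-methyl-5-(5-phenylpentyl)-5,6,7,8-tetrahydroquinolin-4(1H)-one (waltherione H)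
Conditions: [Ir(cod)2]BF4 (10 mol %), 2,2'-bis(diphenylphosphino)biphenyl (10 mol %), 13 (4 equiv, added in portions), PhCl, 130 °C, sealed tube
Reagents that add atoms: none
Why: Proposed new method: the cationic monovalent iridium centre binds the C4 carbonyl oxygen of ring A (a vinylogous amide oxygen, the most Lewis-basic site of 12), inserts into the peri C5–H bond of ring B through a five-membered O4–C4–C4a–C5–Ir chelate, adds the Ir–H bond across the terminal alkene 13 in the anti-Markovnikov sense and forms the linear C5–CH2 bond by C–C reductive elimination, so that no atom is lost. The closest known reaction types are the carbonyl-directed Murai-type addition of ortho C(sp2)–H bonds of aryl ketones to alkenes and the directed addition of secondary C(sp3)–H bonds next to nitrogen to terminal alkenes under cationic iridium–bisphosphine catalysis; new here is a benzylic-type methylene C–H reached from a ring carbonyl. No ring is closed; the iridacycle is transient. The new C5 stereocentre is set by the substrate: peri strain between N1–OMe and C8–OMe keeps the C8 methoxy group pseudoaxial, the chelated metal lies in the plane of ring A and can reach only the pseudoequatorial C5–H, which in that half-chair is the hydrogen cis to the C8 methoxy group, and C–H insertion and reductive elimination both go with retention, which should give the (5S,8R)-cis product. The step needs site selectivity (C5–H over C8–H, the C2 methyl group and the three OCH3 groups), linear regioselectivity and survival of the N–O bond: only C5–H forms a five-membered chelate with the strong carbonyl donor, the terminal alkene inserts at its unsubstituted carbon for steric reasons, and no external reductant or base is present.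

**Compound list**
1 | cyclohexane-1,2-dione | O=C1CCCCC1=O | starting material
2 | 1,4-dioxaspiro[4.5]decan-6-one (mono-ethylene ketal of 1) | O=C1CCCCC12OCCO2 | intermediate
3 | methyl 2-methoxyacetate | COCC(=O)OC | starting material
4 | 7-(2-methoxyacetyl)-1,4-dioxaspiro[4.5]decan-6-one (β-diketone, largely enolised) | COCC(=O)C1CCCC2(OCCO2)C1=O | intermediate
5 | N-methoxy-N-methylacetamide | CC(=O)N(C)OC | starting material
6 | 2-methoxy-1-(6-oxo-1,4-dioxaspiro[4.5]decan-7-yl)butane-1,3-dione (triketone) | CC(=O)C(OC)C(=O)C1CCCC2(OCCO2)C1=O | intermediate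
7 | 3-methoxy-2-methyl-6,7-dihydro-5H-spiro[chromene-8,2'-[1,3]dioxolan]-4-one (tetrahydrochromen-4-one with ethylene ketal at C8) | COc1c(C)oc2c(c1=O)CCCC21OCCO1 | intermediate
8 | O-methylhydroxylamine hydrochloride | CON.Cl | starting material
9 | 1,3-dimethoxy-2-methyl-6,7-dihydro-5H-spiro[quinoline-8,2'-[1,3]dioxolan]-4(1H)-one (N-methoxy-4-pyridone with ethylene ketal at C8) | COc1c(C)n(OC)c2c(c1=O)CCCC21OCCO1 | intermediate
10 | 1,3-dimethoxy-2-methyl-6,7-dihydroquinoline-4,8(1H,5H)-dione | COc1c(C)n(OC)c2c(c1=O)CCCC2=O | intermediate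
11 | (R)-8-hydroxy-1,3-dimethoxy-2-methyl-5,6,7,8-tetrahydroquinolin-4(1H)-one | COc1c(C)n(OC)c2c(c1=O)CCC[C@H]2O | intermediate
12 | (R)-1,3,8-trimethoxy-2-methyl-5,6,7,8-tetrahydroquinolin-4(1H)-one | COc1c(C)n(OC)c2c(c1=O)CCC[C@H]2OC | intermediate
13 | 5-phenylpent-1-ene | C=CCCCc1ccccc1 | starting material
14 | (5S,8R)-1,3,8-trimethoxy-2-methyl-5-(5-phenylpentyl)-5,6,7,8-tetrahydroquinolin-4(1H)-one (waltherione H; chain and C8 methoxy cis) | COc1c(C)n(OC)c2c(c1=O)[C@@H](CCCCCc1ccccc1)CC[C@H]2OC | target

**Totals**
Total step count: 8. Longest linear sequence: 8 steps (1 to 14).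

**Steps most likely to fail**

Step 8. The iridium may not insert into the secondary C5–H bond. Alternatively, β-hydride elimination from the C5–Ir intermediate may lead to transfer dehydrogenation of ring B, the low-valent metal may insert into the N–O bond, the terminal alkene may isomerise to unreactive internal alkenes, or facial discrimination at C5 may be poor. The fallback uses known chemistry and attaches the chain first; it sets out from 2 and 13 and comes back to the route at 14. Ketone 2 is dehydrogenated (IBX, DMSO, 70 °C) to 1,4-dioxaspiro[4.5]dec-7-en-6-one F1. Alkene 13 is hydrozirconated with Cp2Zr(H)Cl and the alkylzirconium is added to F1 with CuCl, AgNTf2 and a chiral phosphoramidite (copper-catalysed asymmetric conjugate addition, using the ligand antipode that gives the S adduct). This should give (S)-8-(5-phenylpentyl)-1,4-dioxaspiro[4.5]decan-6-one F2. F2 then passes through the chemistry of steps 2 to 7 with the chain in place: Claisen condensation with 3 gives (8S)-7-(2-methoxyacetyl)-8-(5-phenylpentyl)-1,4-dioxaspiro[4.5]decan-6-one F3; dianion acetylation with 5 and cyclodehydration give (5S)-3-methoxy-2-methyl-5-(5-phenylpentyl)-6,7-dihydro-5H-spiro[chromene-8,2'-[1,3]dioxolan]-4-one F4; exchange with 8 gives (5S)-1,3-dimethoxy-2-methyl-5-(5-phenylpentyl)-6,7-dihydro-5H-spiro[quinoline-8,2'-[1,3]dioxolan]-4(1H)-one F5; ketal hydrolysis gives (S)-1,3-dimethoxy-2-methyl-5-(5-phenylpentyl)-6,7-dihydroquinoline-4,8(1H,5H)-dione F6; transfer hydrogenation with the (R,R)-TsDPEN ruthenium catalyst gives (5S,8R)-8-hydroxy-1,3-dimethoxy-2-methyl-5-(5-phenylpentyl)-5,6,7,8-tetrahydroquinolin-4(1H)-one F7; O-methylation (NaH, MeI) gives 14.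

Step 4. The exchange may stall after ring opening, or the ring may fail to reclose at the hindered C8a because the N-methoxy group clashes with the spiroketal; partial loss of the ketal under the buffered conditions would expose a second carbonyl to oxime ether formation. The fallback brings nitrogen in with a free N–OH and forms the O–CH3 bond afterwards; it sets out from 7 and comes back at 9. Pyranone 7 is heated with NH2OH·HCl and NaOAc in EtOH to give 1-hydroxy-3-methoxy-2-methyl-6,7-dihydro-5H-spiro[quinoline-8,2'-[1,3]dioxolan]-4(1H)-one F8. F8 is methylated at the N–O oxygen (MeI, K2CO3, DMF, rt) to give 9.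

Step 6. Facial selectivity may be poor, because the peri N–OMe group and the polar ring A may disturb the aryl/alkyl discrimination on which the catalyst relies. The fallback replaces asymmetric reduction by resolution; it sets out from 10 and comes back at 11. Ketone 10 is reduced with NaBH4 (MeOH, 0 °C) to racemic 8-hydroxy-1,3-dimethoxy-2-methyl-5,6,7,8-tetrahydroquinolin-4(1H)-one F9. Lipase-catalysed acylation (Candida antarctica lipase B, vinyl acetate, MTBE), which by the usual preference for secondary carbinols should acylate the R enantiomer, gives (R)-1,3-dimethoxy-2-methyl-4-oxo-1,4,5,6,7,8-hexahydroquinolin-8-yl acetate F10. The unreacted (S)-8-hydroxy-1,3-dimethoxy-2-methyl-5,6,7,8-tetrahydroquinolin-4(1H)-one F11 is separated and oxidised back to 10 with MnO2 for recycling. Methanolysis of F10 (K2CO3, MeOH) gives 11.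

**Further compounds**
F1 | step 8 | 1,4-dioxaspiro[4.5]dec-7-en-6-one | O=C1C=CCCC12OCCO2
F2 | step 8 | (S)-8-(5-phenylpentyl)-1,4-dioxaspiro[4.5]decan-6-one | O=C1C[C@@H](CCCCCc2ccccc2)CCC13OCCO3
F3 | step 8 | (8S)-7-(2-methoxyacetyl)-8-(5-phenylpentyl)-1,4-dioxaspiro[4.5]decan-6-one | O=C1C(C(=O)COC)[C@@H](CCCCCc2ccccc2)CCC13OCCO3
F4 | step 8 | (5S)-3-methoxy-2-methyl-5-(5-phenylpentyl)-6,7-dihydro-5H-spiro[chromene-8,2'-[1,3]dioxolan]-4-one | COc1c(C)oc2c(c1=O)[C@@H](CCCCCc1ccccc1)CCC21OCCO1
F5 | step 8 | (5S)-1,3-dimethoxy-2-methyl-5-(5-phenylpentyl)-6,7-dihydro-5H-spiro[quinoline-8,2'-[1,3]dioxolan]-4(1H)-one | COc1c(C)n(OC)c2c(c1=O)[C@@H](CCCCCc1ccccc1)CCC21OCCO1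
F6 | step 8 | (S)-1,3-dimethoxy-2-methyl-5-(5-phenylpentyl)-6,7-dihydroquinoline-4,8(1H,5H)-dione | COc1c(C)n(OC)c2c(c1=O)[C@@H](CCCCCc1ccccc1)CCC2=O
F7 | step 8 | (5S,8R)-8-hydroxy-1,3-dimethoxy-2-methyl-5-(5-phenylpentyl)-5,6,7,8-tetrahydroquinolin-4(1H)-one | COc1c(C)n(OC)c2c(c1=O)[C@@H](CCCCCc1ccccc1)CC[C@H]2O
F8 | step 4 | 1-hydroxy-3-methoxy-2-methyl-6,7-dihydro-5H-spiro[quinoline-8,2'-[1,3]dioxolan]-4(1H)-one | COc1c(C)n(O)c2c(c1=O)CCCC21OCCO1
F9 | step 6 | racemic 8-hydroxy-1,3-dimethoxy-2-methyl-5,6,7,8-tetrahydroquinolin-4(1H)-one | COc1c(C)n(OC)c2c(c1=O)CCCC2O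
F10 | step 6 | (R)-1,3-dimethoxy-2-methyl-4-oxo-1,4,5,6,7,8-hexahydroquinolin-8-yl acetate | COc1c(C)n(OC)c2c(c1=O)CCC[C@H]2OC(C)=O
F11 | step 6 | (S)-8-hydroxy-1,3-dimethoxy-2-methyl-5,6,7,8-tetrahydroquinolin-4(1H)-one | COc1c(C)n(OC)c2c(c1=O)CCC[C@@H]2O
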